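**Retrosynthetic overview**

1. The route rests on ring C, a benzopyran: its O1–C8a–C4a–C4 atoms are an ortho-quinone methide of ring A (methoxy-substituted at C4, which is at the aldehyde oxidation level), and its C2–C3 atoms are an electron-rich (E)-arylvinyl acetate of ring B that already carries the C3 oxygen. O1–C2 and C3–C4 are cut together as a [4+2].
2. After the cycloaddition the C4 methoxy carbon is raised to the ketone (acetate exchanged for a silyl ether, hydrolysis, Dess–Martin oxidation), then all protecting groups are removed.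
3. Ring A partner: 2,4,6-trihydroxybenzaldehyde, bis-MOM ether, O-tert-prenyl ether, Claisen shift to the later C8, dimethyl acetal.
4. Ring B partner: resorcinol bis-MOM ether, three directed lithiations (geranyl, prenyl, formyl), boron–Wittig to the (E)-alkenylboronate, trifluoroborate, copper-catalysed acetoxylation with retention of geometry.
5. Rings A and B are aromatic from the start; ring C is the only ring formed, in the key step.

Key step: step 12

**Remarks on the chemistry (assumptions)**

- The tert-prenyl carbonate used in step 2 is taken as a purchasable reagent.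
- Which antipode of the BINOL phosphoric acid leads to the (2R,3R) series cannot be predicted with certainty; it is chosen by trial.
- The C4 methoxy and C4 hydroxy compounds after the key step are written as the 3,4-trans isomers; the C4 epimers would be carried through in the same way, because C4 ends as the carbonyl carbon.
- Geranyl = (2E)-3,7-dimethylocta-2,6-dien-1-yl; prenyl = 3-methylbut-2-en-1-yl; MOM = methoxymethyl.

**Route**

Step 1
Reactants: 1 2,4,6-trihydroxybenzaldehyde
Product: 2 2-hydroxy-4,6-bis(methoxymethoxy)benzaldehyde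
Conditions: MOMCl (2.2 equiv), iPr2NEt, CH2Cl2, 0 °C → rt
Reagents that add atoms: chloromethyl methyl ether (MOMCl), COCCl
Why: Williamson-type MOM etherification in which one ortho hydroxyl stays hydrogen-bonded to the aldehyde and is left free, which is the phenol later needed as O1.

Step 2
Reactants: 2 2-hydroxy-4,6-bis(methoxymethoxy)benzaldehyde; 3 tert-butyl (2-methylbut-3-en-2-yl) carbonate
Product: 4 2-[(2-methylbut-3-en-2-yl)oxy]-4,6-bis(methoxymethoxy)benzaldehyde
Conditions: 3 (1.5 equiv), Pd(PPh3)4 (5 mol %), THF, 0 °C → rt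
Reagents that add atoms: none
Why: Tsuji–Trost O-allylation in which the phenoxide attacks the more substituted terminus of the 1,1-dimethylallyl palladium complex and gives the tertiary aryl ether needed for a regiospecific ortho shift.

Step 3
Reactants: 4 2-[(2-methylbut-3-en-2-yl)oxy]-4,6-bis(methoxymethoxy)benzaldehyde
Product: 5 2-hydroxy-4,6-bis(methoxymethoxy)-3-prenylbenzaldehyde
Conditions: toluene, 110 °C
Reagents that add atoms: none
Why: Aromatic Claisen [3,3] rearrangement delivers the allyl unit with allylic inversion, as a normal prenyl group, to the only free ortho carbon (the later C8), and tautomerisation restores the phenol.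

Step 4
Reactants: 5 2-hydroxy-4,6-bis(methoxymethoxy)-3-prenylbenzaldehyde
Product: 6 2-(dimethoxymethyl)-3,5-bis(methoxymethoxy)-6-prenylphenol (ring A acetal)
Conditions: HC(OMe)3 (10 equiv), MeOH, CSA (2 mol %), rt; Et3N quench; used without chromatography on silica
Reagents that add atoms: trimethyl orthoformate, COC(OC)OC; methanol, CO
Why: Acid-catalysed acetalisation driven by the orthoester as water scavenger, with catalytic acid at room temperature and an amine quench mild enough for the aryl MOM ethers and the ortho-prenyl phenol.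

Step 5
Reactants: 7 resorcinol
Product: 8 1,3-bis(methoxymethoxy)benzene
Conditions: MOMCl (2.5 equiv), iPr2NEt, CH2Cl2, 0 °C → rt
Reagents that add atoms: chloromethyl methyl ether (MOMCl), COCCl
Why: Double MOM etherification installs the two directing groups for the three metalations that follow.

Step 6
Reactants: 8 1,3-bis(methoxymethoxy)benzene; 9 geranyl bromide
Product: 11 2-geranyl-1,3-bis(methoxymethoxy)benzene, via 2-lithio-1,3-bis(methoxymethoxy)benzene 10 (not isolated)
Conditions: n-BuLi, THF, 0 °C → rt; CuI (10 mol %), 9, −20 °C → rt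
Reagents that add atoms: none
Why: Directed ortho-metalation at the carbon flanked by both MOM ethers, then copper-catalysed SN2 allylation that keeps the E geometry of the geranyl unit.

Step 7
Reactants: 11 2-geranyl-1,3-bis(methoxymethoxy)benzene; 12 prenyl bromide
Product: 14 2-geranyl-1,3-bis(methoxymethoxy)-4-prenylbenzene, via 4-lithio-2-geranyl-1,3-bis(methoxymethoxy)benzene 13 (not isolated)
Conditions: n-BuLi, TMEDA, THF, −20 → 0 °C; CuI (10 mol %), 12, −20 °C → rt
Reagents that add atoms: none
Why: Second directed ortho-metalation at one of the two equivalent positions ortho to a MOM ether, where chelation-guided ring lithiation is expected to outrun deprotonation of the ArCH2 allyl position, followed by SN2 allylation.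

Step 8
Reactants: 14 2-geranyl-1,3-bis(methoxymethoxy)-4-prenylbenzene
Product: 16 3-geranyl-2,4-bis(methoxymethoxy)-5-prenylbenzaldehyde, via [3-geranyl-2,4-bis(methoxymethoxy)-5-prenylphenyl]lithium 15 (not isolated)
Conditions: n-BuLi, TMEDA, THF, 0 °C; DMF, −78 °C → rt; aq. NH4Cl
Reagents that add atoms: N,N-dimethylformamide, CN(C)C=O
Why: Third directed ortho-metalation at the last carbon ortho to a MOM ether and Bouveault-type formylation of the aryllithium with DMF.

Step 9
Reactants: 16 3-geranyl-2,4-bis(methoxymethoxy)-5-prenylbenzaldehyde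
Product: 17 (E)-2-[3-geranyl-2,4-bis(methoxymethoxy)-5-prenylphenyl]vinylboronic acid pinacol ester
Conditions: CH2(Bpin)2, LiTMP, THF, 0 °C; then 16, −78 °C → rt; aq. NH4Cl
Reagents that add atoms: bis(pinacolato)borylmethane, CC1(C)OB(CB2OC(C)(C)C(C)(C)O2)OC1(C)C
Why: Boron–Wittig olefination, in which addition of the α-boryl carbanion and syn elimination of a boron–oxygen fragment give the trans alkenylboronate from an aryl aldehyde and fix the E geometry.

Step 10
Reactants: 17 (E)-alkenylboronic acid pinacol ester of ring B
Product: 18 potassium (E)-trifluoro{2-[3-geranyl-2,4-bis(methoxymethoxy)-5-prenylphenyl]vinyl}borate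
Conditions: KHF2 (aq.), MeOH, rt
Reagents that add atoms: potassium hydrogen difluoride, [K+].F[H-]F
Why: Standard conversion of a pinacol boronate into the trifluoroborate, the boron form for which the oxidative C–O coupling is established.

Step 11
Reactants: 18 potassium (E)-alkenyltrifluoroborate of ring B
Product: 19 (E)-2-[3-geranyl-2,4-bis(methoxymethoxy)-5-prenylphenyl]vinyl acetate
Conditions: AcOH, CuBr (10 mol %), DMAP, 4 Å MS, O2 (1 atm), MeCN, 60 °C
Reagents that add atoms: acetic acid, CC(=O)O
Why: Chan–Lam-type oxidative copper coupling of an alkenyltrifluoroborate with a carboxylic acid goes with retention of alkene geometry and so gives the E enol acetate, whereas ruthenium-catalysed anti-Markovnikov addition of acetic acid to the corresponding arylalkyne would give mainly the Z isomer.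

Step 12
Reactants: 6 ring A acetal; 19 ring B (E)-arylvinyl acetate
Product: 21 (2R,3S,4R)-3-acetoxy-4-methoxyflavan tetra-MOM ether (8-prenyl; 3'-geranyl; 5'-prenyl), via ring A 4-methoxy ortho-quinone methide 20 (not isolated)
Conditions: 3,3'-bis(2,4,6-triisopropylphenyl)-1,1'-binaphthyl-2,2'-diyl hydrogen phosphate (TRIP, 10 mol %, using the enantiomer that gives the (2R,3S,4R) product), 5 Å MS, toluene, −30 → 0 °C; 19 (1.5 equiv), slow addition of 6
Reagents that add atoms: none
Why: Proposed new method: the chiral phosphoric acid protonates an acetal oxygen of 6 and methanol leaves, giving the O-methyl oxocarbenium ion/4-methoxy ortho-quinone methide 20 held to the phosphate by a hydrogen bond, after which the acetoxy-bearing carbon of 19 bonds to C4 and the phenol oxygen captures C2; the closest known reaction type is the Brønsted-acid- and chiral-phosphoric-acid-catalysed inverse-demand [4+2] addition of ortho-quinone methides to styrenes that gives 2-arylchromans. Ring C closes as a six-membered ring by an asynchronous hetero-Diels–Alder cycloaddition, which in the stepwise limit is a Prins-type C3–C4 bond formation followed by six-membered O1–C2 closure onto the benzylic cation. C2 and C3 should come out trans because addition is suprafacial on the E alkene and, if a cation intervenes, because closure places aryl and acetoxy equatorial; the absolute configuration at C3, and with it C2, is set by the face of the phosphate-bound quinone methide left open by the 3,3'-aryl groups, and C4 is expected trans to the acetate but later becomes a carbonyl carbon. The step needs regioselectivity, which the 2,4-dialkoxyaryl group secures by stabilising positive charge at C2 while the weakly donating acetoxy group cannot invert the alkene polarity. It also needs chemoselectivity for this conjugated alkene over the four isolated trisubstituted alkenes and over C6 of ring A, which an excess of 19, slow addition of 6 and low temperature are meant to secure. The molecular sieves take up the methanol so that it neither reverses the ionisation nor intercepts the benzylic cation.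

Step 13
Reactants: 21 3-acetoxy-4-methoxyflavan tetra-MOM ether
Product: 22 (2R,3S,4R)-4-methoxyflavan-3-ol tetra-MOM ether
Conditions: K2CO3 (0.5 equiv), MeOH/THF, 0 °C → rt
Reagents that add atoms: none
Why: Base-catalysed transesterification of the secondary acetate, which is safe here because with C4 still an ether no centre is enolisable and C2 and C3 are untouched.

Step 14
Reactants: 22 4-methoxyflavan-3-ol tetra-MOM ether
Product: 23 (2R,3S,4R)-3-(tert-butyldimethylsilyloxy)-4-methoxyflavan tetra-MOM ether
Conditions: TBSCl, imidazole, DMAP (cat.), DMF, 40 °C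
Reagents that add atoms: tert-butyldimethylsilyl chloride, CC(C)(C)[Si](C)(C)Cl
Why: Silylation under conditions free of Lewis acid puts a non-participating, non-migrating group on O3 before C4 is ionised, since a 3-acyloxy group would trap the C4 cation as an acetoxonium ion and scramble the acyl position.

Step 15
Reactants: 23 3-silyloxy-4-methoxyflavan tetra-MOM ether
Product: 24 (2R,3S,4R)-3-(tert-butyldimethylsilyloxy)flavan-4-ol tetra-MOM ether
Conditions: CSA (10 mol %), MeCN/H2O (5:1), 0 °C → rt; NaHCO3 quench
Reagents that add atoms: water, O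
Why: SN1 hydrolysis, in which the C4 methyl ether on a benzylic carbon ortho and para to the ring A oxygens ionises under mild acid and water in large excess captures the cation, while aryl MOM and secondary TBS ethers should persist.

Step 16
Reactants: 24 3-silyloxyflavan-4-ol tetra-MOM ether
Product: 25 (2R,3R)-3-(tert-butyldimethylsilyloxy)flavan-4-one tetra-MOM ether
Conditions: Dess–Martin periodinane, NaHCO3, CH2Cl2, 0 °C → rt
Reagents that add atoms: none
Why: Dess–Martin oxidation of the benzylic secondary alcohol under buffered, non-epimerising conditions, to which the trisubstituted alkenes are inert.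

Step 17
Reactants: 25 3-silyloxyflavan-4-one tetra-MOM ether
Product: 26 (2R,3R)-3,5,7-trihydroxy-2-[3-geranyl-2,4-dihydroxy-5-prenylphenyl]-8-prenylchroman-4-one (CNP0149909.1)
Conditions: HCl (3 M in MeOH), THF, 40 °C
Reagents that add atoms: none
Why: Acid-catalysed acetal exchange removes the four aryl MOM ethers and methanolysis cleaves the silyl ether, while the 2,3-trans arrangement is the thermodynamically favoured one and is not expected to change under acid.

**Compound list**

1 | 2,4,6-trihydroxybenzaldehyde | O=Cc1c(O)cc(O)cc1O | starting material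
2 | 2-hydroxy-4,6-bis(methoxymethoxy)benzaldehyde | O=Cc1c(O)cc(OCOC)cc1OCOC | intermediate
3 | tert-butyl (2-methylbut-3-en-2-yl) carbonate | C=CC(C)(C)OC(=O)OC(C)(C)C | starting material
4 | 2-[(2-methylbut-3-en-2-yl)oxy]-4,6-bis(methoxymethoxy)benzaldehyde | O=Cc1c(OC(C)(C)C=C)cc(OCOC)cc1OCOC | intermediate
5 | 2-hydroxy-4,6-bis(methoxymethoxy)-3-prenylbenzaldehyde | O=Cc1c(O)c(CC=C(C)C)c(OCOC)cc1OCOC | intermediate
6 | 2-(dimethoxymethyl)-3,5-bis(methoxymethoxy)-6-prenylphenol (ring A acetal) | COC(OC)c1c(OCOC)cc(OCOC)c(CC=C(C)C)c1O | intermediate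
7 | resorcinol | Oc1cccc(O)c1 | starting material
8 | 1,3-bis(methoxymethoxy)benzene | COCOc1cccc(OCOC)c1 | intermediate
9 | geranyl bromide | CC(C)=CCC/C(C)=C/CBr | starting material
10 | 2-lithio-1,3-bis(methoxymethoxy)benzene (not isolated) | [Li]c1c(OCOC)cccc1OCOC | intermediate
11 | 2-geranyl-1,3-bis(methoxymethoxy)benzene | CC(C)=CCC/C(C)=C/Cc1c(OCOC)cccc1OCOC | intermediate
12 | prenyl bromide | CC(C)=CCBr | starting material
13 | 4-lithio-2-geranyl-1,3-bis(methoxymethoxy)benzene (not isolated) | CC(C)=CCC/C(C)=C/Cc1c(OCOC)c([Li])ccc1OCOC | intermediate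
14 | 2-geranyl-1,3-bis(methoxymethoxy)-4-prenylbenzene | CC(C)=CCC/C(C)=C/Cc1c(OCOC)c(CC=C(C)C)ccc1OCOC | intermediate
15 | [3-geranyl-2,4-bis(methoxymethoxy)-5-prenylphenyl]lithium (not isolated) | CC(C)=CCC/C(C)=C/Cc1c(OCOC)c(CC=C(C)C)cc([Li])c1OCOC | intermediate
16 | 3-geranyl-2,4-bis(methoxymethoxy)-5-prenylbenzaldehyde | CC(C)=CCC/C(C)=C/Cc1c(OCOC)c(CC=C(C)C)cc(C=O)c1OCOC | intermediate
17 | (E)-2-[3-geranyl-2,4-bis(methoxymethoxy)-5-prenylphenyl]vinylboronic acid pinacol ester | CC(C)=CCC/C(C)=C/Cc1c(OCOC)c(CC=C(C)C)cc(/C=C/B2OC(C)(C)C(C)(C)O2)c1OCOC | intermediate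
18 | potassium (E)-trifluoro{2-[3-geranyl-2,4-bis(methoxymethoxy)-5-prenylphenyl]vinyl}borate | CC(C)=CCC/C(C)=C/Cc1c(OCOC)c(CC=C(C)C)cc(/C=C/[B-](F)(F)F)c1OCOC.[K+] | intermediate
19 | (E)-2-[3-geranyl-2,4-bis(methoxymethoxy)-5-prenylphenyl]vinyl acetate | CC(C)=CCC/C(C)=C/Cc1c(OCOC)c(CC=C(C)C)cc(/C=C/OC(C)=O)c1OCOC | intermediate
20 | 6-(methoxymethylene)-3,5-bis(methoxymethoxy)-2-prenylcyclohexa-2,4-dien-1-one, the ring A 4-methoxy ortho-quinone methide (not isolated; exocyclic alkene geometry not fixed) | COC=C1C(=O)C(CC=C(C)C)=C(OCOC)C=C1OCOC | intermediate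
21 | (2R,3S,4R)-3-acetoxy-4-methoxy-5,7-bis(methoxymethoxy)-8-prenyl-2-[3-geranyl-2,4-bis(methoxymethoxy)-5-prenylphenyl]chroman | CC(C)=CCC/C(C)=C/Cc1c(OCOC)c(CC=C(C)C)cc([C@H]2Oc3c(CC=C(C)C)c(OCOC)cc(OCOC)c3[C@@H](OC)[C@@H]2OC(C)=O)c1OCOC | intermediate
22 | (2R,3S,4R)-4-methoxy-5,7-bis(methoxymethoxy)-8-prenyl-2-[3-geranyl-2,4-bis(methoxymethoxy)-5-prenylphenyl]chroman-3-ol | CC(C)=CCC/C(C)=C/Cc1c(OCOC)c(CC=C(C)C)cc([C@H]2Oc3c(CC=C(C)C)c(OCOC)cc(OCOC)c3[C@@H](OC)[C@@H]2O)c1OCOC | intermediate
23 | (2R,3S,4R)-3-(tert-butyldimethylsilyloxy)-4-methoxy-5,7-bis(methoxymethoxy)-8-prenyl-2-[3-geranyl-2,4-bis(methoxymethoxy)-5-prenylphenyl]chroman | CC(C)=CCC/C(C)=C/Cc1c(OCOC)c(CC=C(C)C)cc([C@H]2Oc3c(CC=C(C)C)c(OCOC)cc(OCOC)c3[C@@H](OC)[C@@H]2O[Si](C)(C)C(C)(C)C)c1OCOC | intermediate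
24 | (2R,3S,4R)-3-(tert-butyldimethylsilyloxy)-5,7-bis(methoxymethoxy)-8-prenyl-2-[3-geranyl-2,4-bis(methoxymethoxy)-5-prenylphenyl]chroman-4-ol | CC(C)=CCC/C(C)=C/Cc1c(OCOC)c(CC=C(C)C)cc([C@H]2Oc3c(CC=C(C)C)c(OCOC)cc(OCOC)c3[C@@H](O)[C@@H]2O[Si](C)(C)C(C)(C)C)c1OCOC | intermediate
25 | (2R,3R)-3-(tert-butyldimethylsilyloxy)-5,7-bis(methoxymethoxy)-8-prenyl-2-[3-geranyl-2,4-bis(methoxymethoxy)-5-prenylphenyl]chroman-4-one | CC(C)=CCC/C(C)=C/Cc1c(OCOC)c(CC=C(C)C)cc([C@H]2Oc3c(CC=C(C)C)c(OCOC)cc(OCOC)c3C(=O)[C@@H]2O[Si](C)(C)C(C)(C)C)c1OCOC | intermediate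
26 | (2R,3R)-3,5,7-trihydroxy-2-[3-geranyl-2,4-dihydroxy-5-prenylphenyl]-8-prenylchroman-4-one (CNP0149909.1) | CC(C)=CCC/C(C)=C/Cc1c(O)c(CC=C(C)C)cc([C@H]2Oc3c(CC=C(C)C)c(O)cc(O)c3C(=O)[C@@H]2O)c1O | target

**Step count and risks**

Total step count: 17.
Longest linear sequence: 13 steps (steps 5–17, from resorcinol).

Steps most likely to fail:

1. Step 12 (new method). The phosphoric acid may not activate the strongly stabilised oxocarbenium ion enough for attack by a β-acyloxystyrene. The ionised acetal may instead be consumed by Friedel–Crafts self-condensation through C6 of ring A or by Prins attack of the isolated alkenes. Facial control by the phosphate may be poor. A more acidic N-triflyl phosphoramide on the same BINOL backbone, of whichever handedness delivers 21, is the first variation. The fallback uses known chalcone epoxide chemistry and sets out from 5 and 16. The free phenol of 5 is capped (NaH, MOMCl, DMF) to give 2,4,6-tris(methoxymethoxy)-3-prenylbenzaldehyde F1. MeMgBr in THF adds to give the racemic 1-arylethanol F2, and Dess–Martin oxidation gives 2,4,6-tris(methoxymethoxy)-3-prenylacetophenone F3. Claisen–Schmidt condensation of F3 with 16 (KOH, EtOH) gives the (E)-chalcone F4. Juliá–Colonna epoxidation (poly-L-leucine, urea–hydrogen peroxide, DBU, THF), a nucleophilic epoxidation that leaves the isolated alkenes alone, gives the (αR,βS)-epoxychalcone F5. Methanolic HCl then removes the five MOM groups, and the freed 2'-phenol opens the epoxide at the benzylic carbon, closing ring C as the 2,3-trans dihydroflavonol with C3 keeping the configuration of the epoxide α-carbon. The fallback comes back to the route at 26.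

2. Step 11. The oxidative copper coupling may be slow on an ortho-alkoxy, electron-rich alkenylborate, with protodeboronation or oxidative homocoupling taking over. The fallback sets out from 17. Oxidation with NaBO3·4H2O in THF/water gives 2-[3-geranyl-2,4-bis(methoxymethoxy)-5-prenylphenyl]acetaldehyde F6. This is O-acetylated through its enolate (Ac2O, KOAc, 100 °C, or Ac2O, Et3N, DMAP). The E isomer is separated, and the Z material is recycled by methanolysis back to F6. The fallback comes back to the route at 19.

3. Step 17. Under protic acid the freed phenols may add to the neighbouring prenyl and geranyl alkenes (chroman formation), or cleavage of the hindered silyl ether may lag behind. The fallback sets out from 25 and avoids free phenols in the presence of protic acid. TESOTf and 2,2'-bipyridyl in CH2Cl2 at 0 °C exchange the four aryl MOM ethers directly for triethylsilyl ethers, giving the (2R,3R)-3-O-TBS-5,7,2',4'-tetrakis-O-triethylsilyl flavanonol F7. Buffered HF·pyridine in THF then removes all five silyl groups. The fallback comes back to the route at 26.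

**Further compounds**

F1 | step 12 | 2,4,6-tris(methoxymethoxy)-3-prenylbenzaldehyde | O=Cc1c(OCOC)c(CC=C(C)C)c(OCOC)cc1OCOC
F2 | step 12 | racemic 1-[2,4,6-tris(methoxymethoxy)-3-prenylphenyl]ethanol | CC(O)c1c(OCOC)c(CC=C(C)C)c(OCOC)cc1OCOC
F3 | step 12 | 2,4,6-tris(methoxymethoxy)-3-prenylacetophenone | CC(=O)c1c(OCOC)c(CC=C(C)C)c(OCOC)cc1OCOC
F4 | step 12 | (E)-3-[3-geranyl-2,4-bis(methoxymethoxy)-5-prenylphenyl]-1-[2,4,6-tris(methoxymethoxy)-3-prenylphenyl]prop-2-en-1-one | O=C(/C=C/c1cc(CC=C(C)C)c(OCOC)c(C/C=C(\C)CCC=C(C)C)c1OCOC)c1c(OCOC)c(CC=C(C)C)c(OCOC)cc1OCOC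
F5 | step 12 | (αR,βS)-epoxide of chalcone F4 | O=C([C@@H]1O[C@H]1c1cc(CC=C(C)C)c(OCOC)c(C/C=C(\C)CCC=C(C)C)c1OCOC)c1c(OCOC)c(CC=C(C)C)c(OCOC)cc1OCOC
F6 | step 11 | 2-[3-geranyl-2,4-bis(methoxymethoxy)-5-prenylphenyl]acetaldehyde | O=CCc1cc(CC=C(C)C)c(OCOC)c(C/C=C(\C)CCC=C(C)C)c1OCOC
F7 | step 17 | (2R,3R)-3-(tert-butyldimethylsilyloxy)-5,7-bis(triethylsilyloxy)-8-prenyl-2-[3-geranyl-5-prenyl-2,4-bis(triethylsilyloxy)phenyl]chroman-4-one | CC(C)=CCC/C(C)=C/Cc1c(O[Si](CC)(CC)CC)c(CC=C(C)C)cc([C@H]2Oc3c(CC=C(C)C)c(O[Si](CC)(CC)CC)cc(O[Si](CC)(CC)CC)c3C(=O)[C@@H]2O[Si](C)(C)C(C)(C)C)c1O[Si](CC)(CC)CC
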